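The numbers were set for the occasion; what happens was integrated by code.

**Neighbours first.** Noon carries twice the free catalyst of dawn. The question is what that extra catalyst buys in target, since the starting material also falls away by itself and kills free catalyst as it goes.

the same everywhere: starting material 0.20 M; time 40 h
- dawn: free catalyst 0.40 mM
- noon: free catalyst 0.80 mM
- winter: free catalyst 1.5 mM
- spring: free catalyst 3.0 mM
- summer: free catalyst 6.0 mM

    starting material + free catalyst → free catalyst + target (k1 = 0.0022 L mol⁻¹ s⁻¹)
    starting material → side product (k2 = 1.4 × 10⁻⁵ s⁻¹)
    starting material + free catalyst → spent catalyst (k3 = 4.8 × 10⁻⁵ L mol⁻¹ s⁻¹)

- amount of target at the end, in percent of the starting material charged for dawn, noon, winter, spring, summer, in this order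
- how the row runs (rises all the way / rises, then falls / hardly changes / falls all the way / falls, then rises)

- "hardly changes" means that all values lie within two and a half points (for a concentration: within two and a half percent of the largest)
- run time (dawn): 40 h

**Two rivals.** In dawn, the loss to side product halves the starting material in 14 h, and at the start this loss outruns the catalysed route by a factor of 16. The killing step takes starting material more slowly than the catalysed route, by a factor of 45.8. Each step is first order in starting material, so the split depends on [free catalyst].

**Undying catalyst.** With [free catalyst] held at its charge, dawn's share is 5.91%. This capture share, the selectivity for target among the starting material used up, is a ceiling, because free catalyst can only fall. Summer's ceiling is 48.0%.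

**Catalyst at its floor.** The loss to side product alone gives the starting material a lifetime of 19.8 h, while the charged starting material gives free catalyst a lifetime of 28.9 h, which is longer. The ratio of these lifetimes leaves at least 50.4% of the free catalyst. In 40 h, at least 86.7% of the starting material is used up. A flask at that floor from its first moment, with just that much used, yields 2.66% in dawn and 27.7% in summer.

**Between them.** The real flasks start at the ceiling and sink towards the floor, so they lie between the two. Summer's floor yield stands above dawn's ceiling, so this reckoning commits to more target in summer than in dawn. Noon's floor yield of 5.16% stands below dawn's ceiling, so these neighbouring bands overlap, and a rise all the way remains this reckoning's expectation, not something it proves.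

**The check.** The forecast gives 4%, 7.8%, 14%, 25.5% and 42.4%, a row that rises all the way, holding that “more catalyst steadily captures more material for the target”.

**The result.** The simulation gives 4.00%, 7.81%, 14.0%, 25.5% and 42.4%, and the row rises all the way. Dawn's target stands below its capture share of 5.91%, and after 40.0 h dawn's free catalyst is 56.3% of its charge, above the floor of 50.4%. Reckoned for spring's charge, the capture share is 31.8% and the floor yield 16.6%, and spring's target ends between them at 25.5%.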